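Watch one ratio: how long the target has sat, over how long it lasts.

| flask | starting material | enzyme | remark | time |
|---|---|---|---|---|
| Wednesday's | 0.034 M (fed, over 8.0 min) | 0.01 mol% | run made earlier |  |
| north-east | 0.050 M (fed, over 4.0 min) | 0.01 mol% |  | 8.0 min |
| south | 0.050 M (fed, over 2.0 min) | 0.015 mol% |  | 8.0 min |
| south-east | 0.050 M (fed, over 8.0 min) | 0.01 mol% |  | 8.0 min |
| north | 0.050 M (fed, over 4.0 min) | 0.006 mol% |  | 8.0 min |

Wednesday's run (percent of the starting material charged)

| time / min | target / % | starting material / % |
|---|---|---|
| 1.00 | 9.6 | 1.9 |
| 2.00 | 21.3 | 2.5 |
| 3.00 | 31.6 | 1.8 |
| 4.00 | 41.5 | 2.0 |
| 5.00 | 51.2 | 2.6 |

(scatter of a reading: 0.3 percentage points)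

- the numbers in the tables scatter with a standard deviation of 0.3 percentage points
- what may be going on: target -> over-reaction product; starting material + enzyme -> target + enzyme
- percentages count the whole charge, also what has not yet gone in
- no earlier run changes the charge of enzyme; that part of a forecast is a guess

- all flasks from highest to lowest amount of target, in percent of the starting material charged, at 8.0 min (north-east / south / south-east / north)
- the amount of target, in percent of the starting material charged of the flask you put first, at 8.0 min
- the amount of target, in percent of the starting material charged of the flask you put last, at 8.0 min

Wednesday's run gives the lifetime. By 5.00 min its feed has delivered 62.5% of the charge. You read 51.2% as target and 2.6% as starting material, so 8.7 percentage points has gone on. Divide the time-integral of the target readings by that shortfall. You get 14.9 min, the target lifetime, a reading with the scatter of its table.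

If starting material converts as it enters, the mean age of the target is the reading time minus half the feed time. The surviving fraction is then exp(−age/lifetime). South-east has age 4.00 min and survival 76.5%. North-east has 66.8%. South has age 7.00 min and survival 62.5%. My reckoning therefore puts south-east first. North shares north-east's feed at a lower loading, so its place is a guess.

Turn the question round. For south to beat south-east, south-east would have to hold back more than 14 points of the charge unconverted. Wednesday's run, with the same feed time and loading on a leaner charge, held about 2.16%, which is far less. This hold-up (accumulation) is your second thing to watch.

The forecast gives south-east > north > north-east > south, with 75.5% (73.5% to 77.5%) and 61.4% (58% to 64.5%), both a little below my survivals. Its ground: “All starting material is consumed by 8 min, so the main effect is how long target has sat.”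

The flasks give south-east > north > north-east > south, with 75.1% and 62.2%.

    target → over-reaction product (k = 0.00120 s⁻¹)
    starting material + enzyme → target + enzyme, rate k2*[starting material]*[enzyme]/(1 + ([starting material]/Km2) + ([starting material]/Ksi2)^2) (1.50 mM, 7.10 mM, k = 41000 L mol⁻¹ s⁻¹)

The forecast's order held, and both values fell inside its ranges. At 8.00 min south-east holds 1.56% starting material and south 0%. My survivals stand 1.4 points and 0.30 points above these flasks. But at 2.00 min south held 26.9% starting material, so there the feed did not convert as it entered. Now read south-east at 15 min. The age becomes 11.0 min, the ratio 0.738, and the survival 47.8%. That flask gives 46.3% target and 53.7% over-reaction product.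

The data come from a simulation with constants of no real substance, noise included.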